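The numbers in the tables are simulated from invented constants; noise was put on by code.

- Count lifetimes. If one first-order step turns what the substrate has become into target, the unmade share falls as exp(−N), where N is that step's rate constant integrated over the flask's time.

| setting | amber | blue | autumn | midnight |
|---|---|---|---|---|
| substrate | 0.40 M | 0.40 M | 0.40 M | 0.40 M |
| reagent | 0.62 equiv | 2.6 equiv | 1.00 equiv | 3.00 equiv |
| temperature | −25 °C | 0 °C |  |  |
| remark | run made earlier | run made earlier | at −20 °C until 4.0 h, from then on at 20 °C | at 20 °C throughout |
| time |  |  | 8.0 h | 8.0 h |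

- amber (time / h: target / %, substrate / %): 0.417: 0, 19; 1.33: 1, 1; 2.50: 1, 0; 3.00: 1, 0; 5.00: 2, 0; 6.00: 3, 0; 8.00: 4, 0
- blue (time / h: target / %, substrate / %): 0.333: 3, 3; 1.00: 10, 1; 2.00: 23, 1; 3.00: 31, 0

(readings scatter by 1.5 percentage points)

1. the winner by amount of target, in percent of the substrate charged; "neither" if no more than 2 percentage points parts them (autumn / midnight / neither)
2. how much target is there at the end, in percent of the substrate charged: autumn
3. how much target is there at the end, in percent of the substrate charged: midnight



- The substrate step need not be known well: amber reads 1 % substrate at 1.33 h with target at 1 %, so I place the clock of target in a later step and model that as one rate-limiting step.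
- Last readings give 0.124 /h for blue and 0.00510 /h for amber.
- If reagent has no effect on that step (order zero), the gap means 71.9 kJ/mol, so 1.07 /h at 20 °C and 0.0102 /h at −20 °C.
- The cold temperature need not be known well either: autumn's cold half adds 0.0406 to N, its warm half 4.29.
- The reagent order must be known. At order one the gap means 39.6 kJ/mol, and the warm half of autumn counts 0.624, midnight 3.75.
- One-to-one use of reagent in amber would leave 38.0 % of the substrate, more than the 1 % read at 1.33 h, so I read reagent as not spent one to one there, and I judge order zero.
- Autumn's lifetime count, the integrated rate constant of the slow step, is then 4.33, and midnight's is 8.57. Their unmade shares are 1.32 % and 0.0190 %, so I expect a tie at whatever ceiling the two share.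
- The forecast says midnight, with 45 % for autumn and 93 % for midnight, adding “If reagent matters less, it gives more.” I part from it on autumn and on the winner.
- The flasks give neither: autumn 68.4 %, midnight 69.1 %.

    substrate → intermediate B (k = 6.50 /h, Ea = 69.0 kJ/mol)
    intermediate B ⇌ intermediate C (K = 0.990, k = 0.0280 /h, Ea = 80.0 kJ/mol, ΔH = −52.0 kJ/mol)
    intermediate A ⇌ intermediate B (K = 1.20, k = 0.190 /h, Ea = 82.0 kJ/mol, ΔH = 22.0 kJ/mol)
    substrate → intermediate A (k = 0.130 /h, Ea = 76.0 kJ/mol)
    substrate + intermediate A → side product B (k = 0.930 /M/h, Ea = 46.0 kJ/mol)
    substrate ⇌ dormant form (K = 2.40, k = 0.730 /h, Ea = 70.0 kJ/mol, ΔH = 3.00 kJ/mol)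
    intermediate C → side product A (k = 0.110 /h, Ea = 82.0 kJ/mol)
    intermediate C → target (k = 0.190 /h, Ea = 86.0 kJ/mol)
    (constants at −20 °C)

- At 8.00 h my N for autumn leaves 1.32 % of the charge unfinished, and its intermediates A, B and C together hold 0.435 %. Ten times the time moves autumn's target from 68.4 % to 68.7 %, and midnight's from 69.1 % to 69.1 %. Midnight holds side product A at 30.9 % beside that target, and I take 69.1 % as its ceiling for target.
- Midnight's charge held at −5 °C counts 0.548, which on that ceiling gives 29.2 %. The computed flask gives 39.3 %.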